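**Plan**

- Retrosynthesis first removes the eleven O-benzyl groups and the gallate ester C–O bond, then cuts the O1–C2 bond of each chroman, leaving two ketones that each carry an ortho-phenol three atoms away.
- The enabling feature is the tropolone ring of the benzo[7]annulen-5-one (C5 ketone, C6–OH, C7–H, C8 bearing the galloylated chroman, C9–H). It is cut at C6–C7 and C8–C9: C7/C8 are the alkyne of an ynone that adds across C6 and C9 of an oxygen-bridged carbonyl ylide, and the bridge oxygen ends up as the C6 hydroxyl.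
- The ylide comes from an ortho-formyl aryl diazoketone (C5 from CO2, C6 from CH2N2, C9 the formyl carbon). Both ketone side chains are cut at their C(=O)–C(sp or sp2) bond back to one (R)-aryl-lactic Weinreb amide.
- Forward: the aryl-lactate is made by copper-catalysed opening of methyl (R)-glycidate; the ynone and the pentasubstituted benzo ring are built separately; the rhodium step closes the ylide ring and the seven-membered ring; acid gives the tropolone; both chroman rings close by reductive etherification; galloylation and hydrogenolysis finish.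
- Stereochemistry: both C3 centres (R) come from methyl (R)-glycidate; both C2 centres (R, 2,3-cis) are set by hydride addition to cyclic oxocarbenium ions anti to the C3 substituent; the two bridgehead centres of the cycloadduct are temporary.

Key step: step 17

Assumption: both bridge diastereomers of the cycloadduct are carried on together, because both bridgehead centres become sp2 in step 18. Abbreviations in names: Bn = benzyl, MOM = methoxymethyl, TBDPS = tert-butyldiphenylsilyl, Ar = 2,4-bis(benzyloxy)-6-(methoxymethoxy)phenyl, Ar(OH) = 2,4-bis(benzyloxy)-6-hydroxyphenyl.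

**Route**

Step 1
Reactants: 1 3,5-bis(benzyloxy)phenol
Product: 2 1,3-bis(benzyloxy)-5-(methoxymethoxy)benzene
Conditions: MOMCl, i-Pr2NEt, CH2Cl2, 0 °C → rt
Reagents that add atoms: chloromethyl methyl ether, COCCl
Why: Williamson-type O-alkylation of the only free phenol installs the one acid-labile phenol ether of the route, which is also the stronger ortho-directing group for step 2.

Step 2
Reactants: 2 1,3-bis(benzyloxy)-5-(methoxymethoxy)benzene; 3 methyl (R)-glycidate
Product: 6 methyl (2R)-3-Ar-2-hydroxypropanoate, via aryllithium 4 (not isolated), via arylmagnesium bromide 5 (not isolated)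
Conditions: n-BuLi, THF, 0 °C; MgBr2·OEt2, −40 °C; CuI (10 mol %), then 3, −40 → −20 °C; aq. NH4Cl
Reagents that add atoms: none
Why: Directed ortho-metalation should occur at the position flanked by the MOM ether and one benzyl ether, and after transmetalation the copper-catalysed aryl Grignard opens the epoxide by SN2 attack at the unsubstituted C3, so the untouched C2 centre carries the (R)-configuration of 3 into 6.

Step 3
Reactants: 6 methyl (2R)-3-Ar-2-hydroxypropanoate
Product: 7 (2R)-3-Ar-2-hydroxy-N-methoxy-N-methylpropanamide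
Conditions: MeNH(OMe)·HCl, i-PrMgCl, THF, −20 → 0 °C
Reagents that add atoms: N,O-dimethylhydroxylamine hydrochloride, CNOC.Cl
Why: Aminolysis of the ester by the chloromagnesium amide gives the Weinreb amide, with the hydroxyl carried as its magnesium alkoxide and no base present that could enolise the α-centre.

Step 4
Reactants: 7 (2R)-3-Ar-2-hydroxy-N-methoxy-N-methylpropanamide
Product: 8 (2R)-3-Ar-2-[(tert-butyldiphenylsilyl)oxy]-N-methoxy-N-methylpropanamide
Conditions: TBDPSCl, imidazole, DMF, rt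
Reagents that add atoms: tert-butyl(chloro)diphenylsilane, CC(C)(C)[Si](Cl)(c1ccccc1)c1ccccc1
Why: Imidazole-promoted silylation gives a bulky silyl ether that should survive Grignard addition, the rhodium step and the acidic MOM cleavage, and can later be removed by fluoride beside benzyl ethers.

Step 5
Reactants: 8 (2R)-3-Ar-2-[(tert-butyldiphenylsilyl)oxy]-N-methoxy-N-methylpropanamide; 9 ethynylmagnesium bromide
Product: 10 (4R)-5-Ar-4-[(tert-butyldiphenylsilyl)oxy]pent-1-yn-3-one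
Conditions: THF, 0 °C; aq. NH4Cl
Reagents that add atoms: none
Why: Weinreb ketone synthesis: the alkynyl Grignard adds once and the chelated tetrahedral intermediate collapses only on work-up, so the terminal ynone should form without over-addition or α-epimerisation.

Step 6
Reactants: 7 (2R)-3-Ar-2-hydroxy-N-methoxy-N-methylpropanamide
Product: 11 (2R)-3-Ar-2-(benzyloxy)-N-methoxy-N-methylpropanamide
Conditions: NaH, BnBr, n-Bu4NI (cat.), THF, 0 °C → rt
Reagents that add atoms: benzyl bromide, BrCc1ccccc1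
Why: Williamson benzylation of the sodium alkoxide (the amide α-proton is not acidic enough to be removed at 0 °C) protects the benzo-side hydroxyl as an ether that falls in the final hydrogenolysis.

Step 7
Reactants: 12 3-bromo-4,5-dihydroxybenzaldehyde
Product: 13 4-(benzyloxy)-3-bromo-5-hydroxybenzaldehyde
Conditions: BnBr (1 equiv), NaHCO3, NaI (cat.), DMF, 40 °C
Reagents that add atoms: benzyl bromide, BrCc1ccccc1
Why: With a weak base only the more acidic 4-hydroxyl (para to the formyl group, ortho to bromine) is ionised and benzylated (regioselective Williamson etherification), which leaves the 5-hydroxyl free to direct step 8.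

Step 8
Reactants: 13 4-(benzyloxy)-3-bromo-5-hydroxybenzaldehyde
Product: 14 4-(benzyloxy)-5-bromo-3-hydroxy-2-iodobenzaldehyde
Conditions: ICl, pyridine, CH2Cl2, 0 °C → rt
Reagents that add atoms: iodine monochloride, ClI
Why: Electrophilic aromatic iodination is steered by the free phenol to its only open ortho position, between OH and CHO, as in the known 2-halogenation of 3-hydroxy-4-alkoxybenzaldehydes, while the para position is crowded by bromine and the formyl group.

Step 9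
Reactants: 14 4-(benzyloxy)-5-bromo-3-hydroxy-2-iodobenzaldehyde
Product: 15 3,4-bis(benzyloxy)-5-bromo-2-iodobenzaldehyde
Conditions: BnBr, K2CO3, DMF, rt
Reagents that add atoms: benzyl bromide, BrCc1ccccc1
Why: Williamson benzylation of the remaining phenol completes the protection of the catechol.

Step 10
Reactants: 15 3,4-bis(benzyloxy)-5-bromo-2-iodobenzaldehyde
Product: 16 [3,4-bis(benzyloxy)-5-bromo-2-iodophenyl]methanol
Conditions: NaBH4, MeOH/THF, 0 °C
Reagents that add atoms: none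
Why: Borohydride reduction brings the formyl carbon to the alcohol level, at which it can be carried through the organometallic and acid chloride steps.

Step 11
Reactants: 16 [3,4-bis(benzyloxy)-5-bromo-2-iodophenyl]methanol
Product: 17 {[3,4-bis(benzyloxy)-5-bromo-2-iodobenzyl]oxy}(tert-butyl)diphenylsilane
Conditions: TBDPSCl, imidazole, DMF, rt
Reagents that add atoms: tert-butyl(chloro)diphenylsilane, CC(C)(C)[Si](Cl)(c1ccccc1)c1ccccc1
Why: Silylation masks the benzylic alcohol as a bulky, weakly nucleophilic ether that tolerates Grignard and alkyllithium reagents and should not lactonise onto the later acid chloride.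

Step 12
Reactants: 17 {[3,4-bis(benzyloxy)-5-bromo-2-iodobenzyl]oxy}(tert-butyl)diphenylsilane
Product: 19 2,3-bis(benzyloxy)-4-bromo-6-{[(tert-butyldiphenylsilyl)oxy]methyl}benzoic acid, via arylmagnesium chloride 18 (not isolated)
Conditions: i-PrMgCl, THF, −40 °C; CO2 (gas), −40 → 0 °C; dilute HCl to pH 3
Reagents that add atoms: carbon dioxide, O=C=O
Why: Iodine–magnesium exchange is much faster at the aryl iodide than at the aryl bromide, so the Grignard forms only at the former C2, and its carboxylation installs the carbon that becomes C5 of the benzo[7]annulenone.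

Step 13
Reactants: 19 2,3-bis(benzyloxy)-4-bromo-6-{[(tert-butyldiphenylsilyl)oxy]methyl}benzoic acid; 11 (2R)-3-Ar-2-(benzyloxy)-N-methoxy-N-methylpropanamide
Product: 21 2,3-bis(benzyloxy)-4-[(2R)-2-(benzyloxy)-3-Ar-propanoyl]-6-{[(tert-butyldiphenylsilyl)oxy]methyl}benzoic acid, via dilithiated benzoate 20 (not isolated)
Conditions: 19 (1.3 equiv), n-BuLi (2.6 equiv), THF, −78 °C; then 11, −78 → −40 °C; aq. NH4Cl, then dilute HCl to pH 3
Reagents that add atoms: none
Why: One equivalent of n-BuLi forms the lithium carboxylate and the second effects bromine–lithium exchange (Parham-type dianion), and the aryllithium acylates the Weinreb amide to the aryl ketone without touching the α-stereocentre because the tetrahedral chelate persists until work-up.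

Step 14
Reactants: 21 2,3-bis(benzyloxy)-4-[(2R)-2-(benzyloxy)-3-Ar-propanoyl]-6-{[(tert-butyldiphenylsilyl)oxy]methyl}benzoic acid
Product: 23 1-{2,3-bis(benzyloxy)-4-[(2R)-2-(benzyloxy)-3-Ar-propanoyl]-6-{[(tert-butyldiphenylsilyl)oxy]methyl}phenyl}-2-diazoethan-1-one, via acid chloride 22 (not isolated)
Conditions: 1-chloro-N,N,2-trimethylprop-1-en-1-amine, CH2Cl2, 0 °C; then CH2N2 (excess), Et2O, 0 °C
Reagents that add atoms: diazomethane, C=[N+]=[N-]
Why: The α-chloroenamine converts the acid to the acid chloride without releasing HCl (so MOM and silyl ethers survive), and acylation of diazomethane (first stage of the Arndt–Eistert sequence) gives the diazoketone, a second equivalent of diazomethane taking up the HCl.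

Step 15
Reactants: 23 1-{2,3-bis(benzyloxy)-4-[(2R)-2-(benzyloxy)-3-Ar-propanoyl]-6-{[(tert-butyldiphenylsilyl)oxy]methyl}phenyl}-2-diazoethan-1-one
Product: 24 1-{2,3-bis(benzyloxy)-4-[(2R)-2-(benzyloxy)-3-Ar-propanoyl]-6-(hydroxymethyl)phenyl}-2-diazoethan-1-one
Conditions: TBAF, AcOH, THF, 0 °C → rt
Reagents that add atoms: none
Why: Acetic-acid-buffered fluoride cleaves the primary silyl ether while the medium stays too weakly basic to epimerise the α-benzyloxy ketone and too weakly acidic to protonate the diazoketone.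

Step 16
Reactants: 24 1-{2,3-bis(benzyloxy)-4-[(2R)-2-(benzyloxy)-3-Ar-propanoyl]-6-(hydroxymethyl)phenyl}-2-diazoethan-1-one
Product: 25 3,4-bis(benzyloxy)-5-[(2R)-2-(benzyloxy)-3-Ar-propanoyl]-2-(diazoacetyl)benzaldehyde
Conditions: MnO2 (activated, excess), CH2Cl2, rt
Reagents that add atoms: none
Why: MnO2 oxidises the benzylic alcohol selectively to the aldehyde under neutral heterogeneous conditions that should leave the diazoketone untouched.

Step 17
Reactants: 25 3,4-bis(benzyloxy)-5-[(2R)-2-(benzyloxy)-3-Ar-propanoyl]-2-(diazoacetyl)benzaldehyde; 10 (4R)-5-Ar-4-[(tert-butyldiphenylsilyl)oxy]pent-1-yn-3-one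
Product: 27 (6R,9R)-3,4-bis(benzyloxy)-2-[(2R)-2-(benzyloxy)-3-Ar-propanoyl]-8-{(2R)-3-Ar-2-[(tert-butyldiphenylsilyl)oxy]propanoyl}-6,9-dihydro-5H-6,9-epoxybenzo[7]annulen-5-one (one bridge diastereomer drawn, the (6S,9S) isomer is expected beside it), via carbonyl ylide 26 (not isolated)
Conditions: Rh2(OAc)4 (2 mol %), 10 (2 equiv), CH2Cl2, rt, slow addition of 25
Reagents that add atoms: none
Why: Rh2(OAc)4 (divalent rhodium) decomposes the diazoketone to a carbenoid that is captured by a lone pair of the ortho-aldehyde oxygen, closing the first ring (six-membered, O onto the carbenoid carbon) to the aromatic carbonyl ylide 26, a 2-benzopyrylium-4-olate; 26 then adds ynone 10 in a concerted suprafacial 1,3-dipolar (3+2) cycloaddition that forms C6–C7 and C8–C9 and so closes the seven-membered carbocycle across the one-atom oxygen bridge (second ring, intermolecular cycloaddition). The closest known reaction type is the rhodium carbonyl-ylide/alkyne cycloaddition of ortho-acyl aryl diazoketones. The selectivity that matters is regiochemistry: the enolate-like ylide terminus next to the ketone (C6, largest HOMO coefficient) should bond to the unsubstituted β-carbon of the ynone (largest LUMO coefficient), which places the acyl-bearing alkyne carbon at C8 next to the benzylic terminus C9. The two new bridgehead stereocentres (C6, C9) are necessarily cis across the bridge, but the face of the planar ylide is not controlled by the remote (R)-centres, so both bridge diastereomers should form and are taken on together. Ylide formation should win over attack of the carbenoid on the neighbouring benzyl ether oxygen or on the alkyne because the carbonyl oxygen is the better nucleophile, the ylide is aromatic, and 25 is added slowly to an excess of 10.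

Step 18
Reactants: 27 the oxygen-bridged cycloadduct (both bridge diastereomers)
Product: 29 3,4-bis(benzyloxy)-2-[(2R)-2-(benzyloxy)-3-Ar(OH)-propanoyl]-8-{(2R)-3-Ar(OH)-2-[(tert-butyldiphenylsilyl)oxy]propanoyl}-6-hydroxy-5H-benzo[7]annulen-5-one (keto-phenol form, in equilibrium with its lactols), via MOM-protected tropolone 28 (not isolated)
Conditions: TsOH·H2O, CH2Cl2, rt; then MeOH, 40 °C
Reagents that add atoms: none
Why: Acid ionises the bridging ether at the benzylic, allylic C9–O bond and loss of the C6 proton aromatises the ring to the tropolone (the known acid opening of oxygen-bridged cycloheptadienones), after which acid-catalysed acetal exchange with methanol removes both MOM groups while the TBDPS and benzyl ethers should stay.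

Step 19
Reactants: 29 the tropolone bis(keto-phenol)
Product: 30 3,4-bis(benzyloxy)-8-{(2R,3R)-5,7-bis(benzyloxy)-3-[(tert-butyldiphenylsilyl)oxy]chroman-2-yl}-6-hydroxy-2-[(2R,3R)-3,5,7-tris(benzyloxy)chroman-2-yl]-5H-benzo[7]annulen-5-one
Conditions: Et3SiH, TMSOTf, CH2Cl2, −78 → −30 °C; aq. NaHCO3
Reagents that add atoms: none
Why: Reductive etherification: TMSOTf closes each keto-phenol through its lactol to a cyclic oxocarbenium ion in which the C3 substituent sits pseudoaxial to avoid allylic strain with the C2 aryl group, and Et3SiH delivers hydride to the opposite face, which should set both new C2 centres as (R), cis to the C3 oxygen.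

Step 20
Reactants: 30 the bis-chroman tropolone
Product: 31 3,4,6-tris(benzyloxy)-8-{(2R,3R)-5,7-bis(benzyloxy)-3-[(tert-butyldiphenylsilyl)oxy]chroman-2-yl}-2-[(2R,3R)-3,5,7-tris(benzyloxy)chroman-2-yl]-5H-benzo[7]annulen-5-one
Conditions: BnBr, K2CO3, DMF, rt
Reagents that add atoms: benzyl bromide, BrCc1ccccc1
Why: The tropolone hydroxyl is the only acidic OH left and is O-benzylated (Williamson; only the 6-O-ether keeps the benzo ring aromatic), so that the later acylation can reach the secondary alcohol alone.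

Step 21
Reactants: 31 the 6-O-benzyl tropolone silyl ether
Product: 32 3,4,6-tris(benzyloxy)-8-[(2R,3R)-5,7-bis(benzyloxy)-3-hydroxychroman-2-yl]-2-[(2R,3R)-3,5,7-tris(benzyloxy)chroman-2-yl]-5H-benzo[7]annulen-5-one
Conditions: TBAF, AcOH, THF, rt → 40 °C
Reagents that add atoms: none
Why: Buffered fluoride cleaves the Si–O bond selectively, benzyl ethers and the tropone ether being inert, and frees the C3 hydroxyl of the C8 chroman.

Step 22
Reactants: 32 the C3 alcohol; 33 3,4,5-tris(benzyloxy)benzoic acid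
Product: 34 (2R,3R)-5,7-bis(benzyloxy)-2-{3,4,6-tris(benzyloxy)-5-oxo-2-[(2R,3R)-3,5,7-tris(benzyloxy)chroman-2-yl]-5H-benzo[7]annulen-8-yl}chroman-3-yl 3,4,5-tris(benzyloxy)benzoate
Conditions: DCC, DMAP, CH2Cl2, rt
Reagents that add atoms: none
Why: Steglich esterification (carbodiimide activation, DMAP acyl transfer) acylates the single free, hindered secondary alcohol with retention at C3.

Step 23
Reactants: 34 the perbenzylated gallate
Product: 35 (2R,3R)-5,7-dihydroxy-2-{3,4,6-trihydroxy-5-oxo-2-[(2R,3R)-3,5,7-trihydroxychroman-2-yl]-5H-benzo[7]annulen-8-yl}chroman-3-yl 3,4,5-trihydroxybenzoate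
Conditions: H2 (1 atm), Pd(OH)2 on carbon, THF/MeOH, rt
Reagents that add atoms: none
Why: Palladium-catalysed hydrogenolysis cleaves all eleven benzyl C–O bonds (aryl, tropolonyl and alkyl benzyl ethers) under neutral conditions that should leave the gallate ester, the chroman C2–O bonds and the four stereocentres intact.

**Compound list**

1 | 3,5-bis(benzyloxy)phenol | Oc1cc(OCc9ccccc9)cc(OCc9ccccc9)c1 | starting material
2 | 1,3-bis(benzyloxy)-5-(methoxymethoxy)benzene | COCOc1cc(OCc9ccccc9)cc(OCc9ccccc9)c1 | intermediate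
3 | methyl (R)-glycidate | COC(=O)[C@H]1CO1 | starting material
4 | [2,4-bis(benzyloxy)-6-(methoxymethoxy)phenyl]lithium | [Li]c1c(OCOC)cc(OCc9ccccc9)cc1OCc9ccccc9 | intermediate (not isolated)
5 | [2,4-bis(benzyloxy)-6-(methoxymethoxy)phenyl]magnesium bromide | Br[Mg]c1c(OCOC)cc(OCc9ccccc9)cc1OCc9ccccc9 | intermediate (not isolated)
6 | methyl (2R)-3-[2,4-bis(benzyloxy)-6-(methoxymethoxy)phenyl]-2-hydroxypropanoate | COC(=O)[C@H](O)Cc1c(OCOC)cc(OCc9ccccc9)cc1OCc9ccccc9 | intermediate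
7 | (2R)-3-[2,4-bis(benzyloxy)-6-(methoxymethoxy)phenyl]-2-hydroxy-N-methoxy-N-methylpropanamide | CON(C)C(=O)[C@H](O)Cc1c(OCOC)cc(OCc9ccccc9)cc1OCc9ccccc9 | intermediate
8 | (2R)-3-[2,4-bis(benzyloxy)-6-(methoxymethoxy)phenyl]-2-[(tert-butyldiphenylsilyl)oxy]-N-methoxy-N-methylpropanamide | CON(C)C(=O)[C@H](O[Si](c9ccccc9)(c9ccccc9)C(C)(C)C)Cc1c(OCOC)cc(OCc9ccccc9)cc1OCc9ccccc9 | intermediate
9 | ethynylmagnesium bromide | C#C[Mg]Br | starting material
10 | (4R)-5-[2,4-bis(benzyloxy)-6-(methoxymethoxy)phenyl]-4-[(tert-butyldiphenylsilyl)oxy]pent-1-yn-3-one | C#CC(=O)[C@H](O[Si](c9ccccc9)(c9ccccc9)C(C)(C)C)Cc1c(OCOC)cc(OCc9ccccc9)cc1OCc9ccccc9 | intermediate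
11 | (2R)-2-(benzyloxy)-3-[2,4-bis(benzyloxy)-6-(methoxymethoxy)phenyl]-N-methoxy-N-methylpropanamide | CON(C)C(=O)[C@H](OCc9ccccc9)Cc1c(OCOC)cc(OCc9ccccc9)cc1OCc9ccccc9 | intermediate
12 | 3-bromo-4,5-dihydroxybenzaldehyde | O=Cc1cc(Br)c(O)c(O)c1 | starting material
13 | 4-(benzyloxy)-3-bromo-5-hydroxybenzaldehyde | O=Cc1cc(Br)c(OCc9ccccc9)c(O)c1 | intermediate
14 | 4-(benzyloxy)-5-bromo-3-hydroxy-2-iodobenzaldehyde | O=Cc1cc(Br)c(OCc9ccccc9)c(O)c1I | intermediate
15 | 3,4-bis(benzyloxy)-5-bromo-2-iodobenzaldehyde | O=Cc1cc(Br)c(OCc9ccccc9)c(OCc9ccccc9)c1I | intermediate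
16 | [3,4-bis(benzyloxy)-5-bromo-2-iodophenyl]methanol | OCc1cc(Br)c(OCc9ccccc9)c(OCc9ccccc9)c1I | intermediate
17 | {[3,4-bis(benzyloxy)-5-bromo-2-iodobenzyl]oxy}(tert-butyl)diphenylsilane | CC(C)(C)[Si](OCc1cc(Br)c(OCc9ccccc9)c(OCc9ccccc9)c1I)(c9ccccc9)c9ccccc9 | intermediate
18 | [2,3-bis(benzyloxy)-4-bromo-6-{[(tert-butyldiphenylsilyl)oxy]methyl}phenyl]magnesium chloride | CC(C)(C)[Si](OCc1cc(Br)c(OCc9ccccc9)c(OCc9ccccc9)c1[Mg]Cl)(c9ccccc9)c9ccccc9 | intermediate (not isolated)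
19 | 2,3-bis(benzyloxy)-4-bromo-6-{[(tert-butyldiphenylsilyl)oxy]methyl}benzoic acid | CC(C)(C)[Si](OCc1cc(Br)c(OCc9ccccc9)c(OCc9ccccc9)c1C(=O)O)(c9ccccc9)c9ccccc9 | intermediate
20 | lithium 2,3-bis(benzyloxy)-4-lithio-6-{[(tert-butyldiphenylsilyl)oxy]methyl}benzoate | CC(C)(C)[Si](OCc1cc([Li])c(OCc9ccccc9)c(OCc9ccccc9)c1C(=O)O[Li])(c9ccccc9)c9ccccc9 | intermediate (not isolated)
21 | 2,3-bis(benzyloxy)-4-{(2R)-2-(benzyloxy)-3-[2,4-bis(benzyloxy)-6-(methoxymethoxy)phenyl]propanoyl}-6-{[(tert-butyldiphenylsilyl)oxy]methyl}benzoic acid | CC(C)(C)[Si](OCc1cc(C(=O)[C@H](OCc9ccccc9)Cc2c(OCOC)cc(OCc9ccccc9)cc2OCc9ccccc9)c(OCc9ccccc9)c(OCc9ccccc9)c1C(=O)O)(c9ccccc9)c9ccccc9 | intermediate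
22 | acid chloride of 21 | CC(C)(C)[Si](OCc1cc(C(=O)[C@H](OCc9ccccc9)Cc2c(OCOC)cc(OCc9ccccc9)cc2OCc9ccccc9)c(OCc9ccccc9)c(OCc9ccccc9)c1C(Cl)=O)(c9ccccc9)c9ccccc9 | intermediate (not isolated)
23 | 1-{2,3-bis(benzyloxy)-4-[(2R)-2-(benzyloxy)-3-Ar-propanoyl]-6-{[(tert-butyldiphenylsilyl)oxy]methyl}phenyl}-2-diazoethan-1-one | CC(C)(C)[Si](OCc1cc(C(=O)[C@H](OCc9ccccc9)Cc2c(OCOC)cc(OCc9ccccc9)cc2OCc9ccccc9)c(OCc9ccccc9)c(OCc9ccccc9)c1C(=O)C=[N+]=[N-])(c9ccccc9)c9ccccc9 | intermediate
24 | 1-{2,3-bis(benzyloxy)-4-[(2R)-2-(benzyloxy)-3-Ar-propanoyl]-6-(hydroxymethyl)phenyl}-2-diazoethan-1-one | OCc1cc(C(=O)[C@H](OCc9ccccc9)Cc2c(OCOC)cc(OCc9ccccc9)cc2OCc9ccccc9)c(OCc9ccccc9)c(OCc9ccccc9)c1C(=O)C=[N+]=[N-] | intermediate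
25 | 3,4-bis(benzyloxy)-5-{(2R)-2-(benzyloxy)-3-[2,4-bis(benzyloxy)-6-(methoxymethoxy)phenyl]propanoyl}-2-(diazoacetyl)benzaldehyde | O=Cc1cc(C(=O)[C@H](OCc9ccccc9)Cc2c(OCOC)cc(OCc9ccccc9)cc2OCc9ccccc9)c(OCc9ccccc9)c(OCc9ccccc9)c1C(=O)C=[N+]=[N-] | intermediate
26 | 5,6-bis(benzyloxy)-7-[(2R)-2-(benzyloxy)-3-Ar-propanoyl]-2-benzopyrylium-4-olate (carbonyl ylide) | [O-]C1=C[O+]=Cc2cc(C(=O)[C@H](OCc9ccccc9)Cc3c(OCOC)cc(OCc9ccccc9)cc3OCc9ccccc9)c(OCc9ccccc9)c(OCc9ccccc9)c12 | intermediate (not isolated)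
27 | (6R,9R)-3,4-bis(benzyloxy)-2-[(2R)-2-(benzyloxy)-3-Ar-propanoyl]-8-{(2R)-3-Ar-2-[(tert-butyldiphenylsilyl)oxy]propanoyl}-6,9-dihydro-5H-6,9-epoxybenzo[7]annulen-5-one (drawn bridge diastereomer) | O=C1c2c(OCc9ccccc9)c(OCc9ccccc9)c(C(=O)[C@H](OCc9ccccc9)Cc3c(OCOC)cc(OCc9ccccc9)cc3OCc9ccccc9)cc2[C@H]4O[C@@H]1C=C4C(=O)[C@H](O[Si](c9ccccc9)(c9ccccc9)C(C)(C)C)Cc5c(OCOC)cc(OCc9ccccc9)cc5OCc9ccccc9 | intermediate
28 | 3,4-bis(benzyloxy)-2-[(2R)-2-(benzyloxy)-3-Ar-propanoyl]-8-{(2R)-3-Ar-2-[(tert-butyldiphenylsilyl)oxy]propanoyl}-6-hydroxy-5H-benzo[7]annulen-5-one | O=C1C(O)=CC(C(=O)[C@H](O[Si](c9ccccc9)(c9ccccc9)C(C)(C)C)Cc3c(OCOC)cc(OCc9ccccc9)cc3OCc9ccccc9)=Cc2cc(C(=O)[C@H](OCc9ccccc9)Cc4c(OCOC)cc(OCc9ccccc9)cc4OCc9ccccc9)c(OCc9ccccc9)c(OCc9ccccc9)c12 | intermediate (not isolated)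
29 | 3,4-bis(benzyloxy)-2-[(2R)-2-(benzyloxy)-3-Ar(OH)-propanoyl]-8-{(2R)-3-Ar(OH)-2-[(tert-butyldiphenylsilyl)oxy]propanoyl}-6-hydroxy-5H-benzo[7]annulen-5-one | O=C1C(O)=CC(C(=O)[C@H](O[Si](c9ccccc9)(c9ccccc9)C(C)(C)C)Cc3c(O)cc(OCc9ccccc9)cc3OCc9ccccc9)=Cc2cc(C(=O)[C@H](OCc9ccccc9)Cc4c(O)cc(OCc9ccccc9)cc4OCc9ccccc9)c(OCc9ccccc9)c(OCc9ccccc9)c12 | intermediate
30 | 3,4-bis(benzyloxy)-8-{(2R,3R)-5,7-bis(benzyloxy)-3-[(tert-butyldiphenylsilyl)oxy]chroman-2-yl}-6-hydroxy-2-[(2R,3R)-3,5,7-tris(benzyloxy)chroman-2-yl]-5H-benzo[7]annulen-5-one | CC(C)(C)[Si](c9ccccc9)(c9ccccc9)O[C@@H]1Cc2c(OCc9ccccc9)cc(OCc9ccccc9)cc2O[C@@H]1C3=Cc4cc([C@H]5Oc6cc(OCc9ccccc9)cc(OCc9ccccc9)c6C[C@H]5OCc9ccccc9)c(OCc9ccccc9)c(OCc9ccccc9)c4C(=O)C(O)=C3 | intermediate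
31 | 3,4,6-tris(benzyloxy)-8-{(2R,3R)-5,7-bis(benzyloxy)-3-[(tert-butyldiphenylsilyl)oxy]chroman-2-yl}-2-[(2R,3R)-3,5,7-tris(benzyloxy)chroman-2-yl]-5H-benzo[7]annulen-5-one | CC(C)(C)[Si](c9ccccc9)(c9ccccc9)O[C@@H]1Cc2c(OCc9ccccc9)cc(OCc9ccccc9)cc2O[C@@H]1C3=Cc4cc([C@H]5Oc6cc(OCc9ccccc9)cc(OCc9ccccc9)c6C[C@H]5OCc9ccccc9)c(OCc9ccccc9)c(OCc9ccccc9)c4C(=O)C(OCc9ccccc9)=C3 | intermediate
32 | 3,4,6-tris(benzyloxy)-8-[(2R,3R)-5,7-bis(benzyloxy)-3-hydroxychroman-2-yl]-2-[(2R,3R)-3,5,7-tris(benzyloxy)chroman-2-yl]-5H-benzo[7]annulen-5-one | O[C@@H]1Cc2c(OCc9ccccc9)cc(OCc9ccccc9)cc2O[C@@H]1C3=Cc4cc([C@H]5Oc6cc(OCc9ccccc9)cc(OCc9ccccc9)c6C[C@H]5OCc9ccccc9)c(OCc9ccccc9)c(OCc9ccccc9)c4C(=O)C(OCc9ccccc9)=C3 | intermediate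
33 | 3,4,5-tris(benzyloxy)benzoic acid | OC(=O)c1cc(OCc9ccccc9)c(OCc9ccccc9)c(OCc9ccccc9)c1 | starting material
34 | (2R,3R)-5,7-bis(benzyloxy)-2-{3,4,6-tris(benzyloxy)-5-oxo-2-[(2R,3R)-3,5,7-tris(benzyloxy)chroman-2-yl]-5H-benzo[7]annulen-8-yl}chroman-3-yl 3,4,5-tris(benzyloxy)benzoate | O=C(O[C@@H]1Cc2c(OCc9ccccc9)cc(OCc9ccccc9)cc2O[C@@H]1C3=Cc4cc([C@H]5Oc6cc(OCc9ccccc9)cc(OCc9ccccc9)c6C[C@H]5OCc9ccccc9)c(OCc9ccccc9)c(OCc9ccccc9)c4C(=O)C(OCc9ccccc9)=C3)c7cc(OCc9ccccc9)c(OCc9ccccc9)c(OCc9ccccc9)c7 | intermediate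
35 | (2R,3R)-5,7-dihydroxy-2-{3,4,6-trihydroxy-5-oxo-2-[(2R,3R)-3,5,7-trihydroxychroman-2-yl]-5H-benzo[7]annulen-8-yl}chroman-3-yl 3,4,5-trihydroxybenzoate (CNP0259919.2) | O=C(O[C@@H]1Cc2c(O)cc(O)cc2O[C@@H]1c1cc(O)c(=O)c2c(O)c(O)c([C@H]3Oc4cc(O)cc(O)c4C[C@H]3O)cc2c1)c1cc(O)c(O)c(O)c1 | target

**Step count and risks**

Total step count: 23. Longest linear sequence: 17 steps (steps 7–23, from 3-bromo-4,5-dihydroxybenzaldehyde).

Steps most likely to fail:

Step 17. The carbenoid may be diverted before it reaches the aldehyde oxygen (attack on the neighbouring benzyl ether oxygen followed by benzyl shift, or reaction with the alkyne), or the dipolarophile may add in the reverse orientation. The fallback generates the same ylide without a carbene and sets out from 25. Formic acid in CH2Cl2 at rt protonates the diazo carbon and displaces nitrogen to give the α-formyloxy ketone F1. KHCO3 in MeOH at 0 °C removes the formate, and the freed hydroxy ketone closes onto the neighbouring aldehyde to give the lactol F2. Ac2O/pyridine converts it into the lactol acetate F3. Heating F3 with ynone 10 and i-Pr2NEt in toluene eliminates acetic acid across C1/C3 of the isochromanone to release ylide 26, which is trapped as before, and the route is rejoined at 27.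

Step 19. Hydride delivery to the two oxocarbenium ions may show poor facial selectivity, or the C3 configuration may be lost by proton loss from the oxocarbenium ion to the enol ether. The fallback replaces oxocarbenium reduction by catalyst-controlled carbonyl reduction and invertive ring closure, and sets out from 28 (isolated by stopping step 18 before methanol is added). BnBr/K2CO3 in DMF gives the 6-O-benzyl tropolone diketone F5. Corey–Bakshi–Shibata reduction ((S)-2-methyl-oxazaborolidine, BH3·SMe2, THF, −20 °C) should reduce both side-chain aryl ketones to the (1S)-carbinols, giving the diol F6. ZnBr2/n-PrSH in CH2Cl2 removes the MOM groups to give the bis-phenol diol F7. A double Mitsunobu etherification (PPh3, DIAD, THF, 0 °C) closes both rings with inversion at the carbinol carbons, which makes the (2R,3R) chromans, and the route is rejoined at 31.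

Step 18. The acid strength needed to ionise the bridging ether may also cause loss of the silyl or benzyl ethers or enolisation of the α-oxy ketones. The fallback opens the bridge by conjugate addition and elimination and sets out from 27. Catalytic PhSH with Et3N in CH2Cl2 adds thiolate to C7 of the enone, and the resulting enolate expels the C9–O bond (E1cB) to give the hydroxy sulfide F4. F4 loses benzenethiol across C6–C7 to give the tropolone 28. The MOM ethers are then cleaved separately with ZnBr2/n-PrSH, and the route is rejoined at 29.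

**Further compounds**

F1 | step 17 | 3,4-bis(benzyloxy)-5-[(2R)-2-(benzyloxy)-3-Ar-propanoyl]-2-[(formyloxy)acetyl]benzaldehyde | O=Cc1cc(C(=O)[C@H](OCc9ccccc9)Cc2c(OCOC)cc(OCc9ccccc9)cc2OCc9ccccc9)c(OCc9ccccc9)c(OCc9ccccc9)c1C(=O)COC=O
F2 | step 17 | 5,6-bis(benzyloxy)-7-[(2R)-2-(benzyloxy)-3-Ar-propanoyl]-1-hydroxy-1H-isochromen-4(3H)-one (lactol, both C1 epimers) | OC1OCC(=O)c2c(OCc9ccccc9)c(OCc9ccccc9)c(C(=O)[C@H](OCc9ccccc9)Cc3c(OCOC)cc(OCc9ccccc9)cc3OCc9ccccc9)cc12
F3 | step 17 | 5,6-bis(benzyloxy)-7-[(2R)-2-(benzyloxy)-3-Ar-propanoyl]-4-oxo-3,4-dihydro-1H-isochromen-1-yl acetate | CC(=O)OC1OCC(=O)c2c(OCc9ccccc9)c(OCc9ccccc9)c(C(=O)[C@H](OCc9ccccc9)Cc3c(OCOC)cc(OCc9ccccc9)cc3OCc9ccccc9)cc12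
F4 | step 18 | 3,4-bis(benzyloxy)-2-[(2R)-2-(benzyloxy)-3-Ar-propanoyl]-8-{(2R)-3-Ar-2-[(tert-butyldiphenylsilyl)oxy]propanoyl}-6-hydroxy-7-(phenylsulfanyl)-6,7-dihydro-5H-benzo[7]annulen-5-one | O=C1C(O)C(Sc9ccccc9)C(C(=O)[C@H](O[Si](c9ccccc9)(c9ccccc9)C(C)(C)C)Cc3c(OCOC)cc(OCc9ccccc9)cc3OCc9ccccc9)=Cc2cc(C(=O)[C@H](OCc9ccccc9)Cc4c(OCOC)cc(OCc9ccccc9)cc4OCc9ccccc9)c(OCc9ccccc9)c(OCc9ccccc9)c12
F5 | step 19 | 3,4,6-tris(benzyloxy)-2-[(2R)-2-(benzyloxy)-3-Ar-propanoyl]-8-{(2R)-3-Ar-2-[(tert-butyldiphenylsilyl)oxy]propanoyl}-5H-benzo[7]annulen-5-one | O=C1C(OCc9ccccc9)=CC(C(=O)[C@H](O[Si](c9ccccc9)(c9ccccc9)C(C)(C)C)Cc3c(OCOC)cc(OCc9ccccc9)cc3OCc9ccccc9)=Cc2cc(C(=O)[C@H](OCc9ccccc9)Cc4c(OCOC)cc(OCc9ccccc9)cc4OCc9ccccc9)c(OCc9ccccc9)c(OCc9ccccc9)c12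
F6 | step 19 | 3,4,6-tris(benzyloxy)-2-[(1S,2R)-2-(benzyloxy)-1-hydroxy-3-Ar-propyl]-8-{(1S,2R)-3-Ar-2-[(tert-butyldiphenylsilyl)oxy]-1-hydroxypropyl}-5H-benzo[7]annulen-5-one | O=C1C(OCc9ccccc9)=CC([C@H](O)[C@H](O[Si](c9ccccc9)(c9ccccc9)C(C)(C)C)Cc3c(OCOC)cc(OCc9ccccc9)cc3OCc9ccccc9)=Cc2cc([C@H](O)[C@H](OCc9ccccc9)Cc4c(OCOC)cc(OCc9ccccc9)cc4OCc9ccccc9)c(OCc9ccccc9)c(OCc9ccccc9)c12
F7 | step 19 | 3,4,6-tris(benzyloxy)-2-[(1S,2R)-2-(benzyloxy)-1-hydroxy-3-Ar(OH)-propyl]-8-{(1S,2R)-3-Ar(OH)-2-[(tert-butyldiphenylsilyl)oxy]-1-hydroxypropyl}-5H-benzo[7]annulen-5-one | O=C1C(OCc9ccccc9)=CC([C@H](O)[C@H](O[Si](c9ccccc9)(c9ccccc9)C(C)(C)C)Cc3c(O)cc(OCc9ccccc9)cc3OCc9ccccc9)=Cc2cc([C@H](O)[C@H](OCc9ccccc9)Cc4c(O)cc(OCc9ccccc9)cc4OCc9ccccc9)c(OCc9ccccc9)c(OCc9ccccc9)c12
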